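**Retrosynthetic overview**

- The target is the umbelliferone ether of a 2,3-dihydroxy-ent-drim-7-en-11-ol. The C11–O bond is cut by Mitsunobu etherification, and the C9–C11 bond by methylenation and hydroboration of a C9 ketone.
- The strategy rests on ring B: C5–C10 with the C8 methyl, the C7=C8 double bond, a carbonyl at C9, the C5 stereocentre and a C4 isopropenyl group (the gem-dimethyl carbon one hydrogen short) are the atoms of (S)-carvone.
- Key disconnection C3–C4: ring A is closed when a C4 tertiary radical, made by hydrogen-atom transfer to the isopropenyl CH2, adds 6-exo to a C3 aldehyde.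
- C10 is made quaternary by two enolate alkylations (methyl first, then the C1–C3 unit anti to the isopropenyl group). C2 comes from (S)-solketal.
- Ring order: B (carvone), then A (key step), then attachment of the coumarin.

Key step: step 8

Remark: drimane numbering (C1–C12) is used for all intermediates, including the monocyclic ones. The target is an ent-drimane: C10 methyl and C5 hydrogen trans, C11 cis to the C10 methyl, and the 2,3-diol trans-diequatorial.

**Route**

Step 1
Reactants: 1 (S)-carvone
Product: 3 6-methylcarvone (C6 epimers; trans expected as the main one), via carvone lithium dienolate 2 (not isolated)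
Conditions: LDA, THF, −78 °C; MeI, −78 → 0 °C
Reagents that add atoms: iodomethane, CI
Why: Kinetic deprotonation gives the cross-conjugated α′-enolate and enolate alkylation (SN2) puts the methyl on the future C10; the new centre need not be controlled because the same carbon is enolised again in step 3.

Step 2
Reactants: 4 (S)-solketal
Product: 5 triflate of (S)-solketal
Conditions: Tf2O, 2,6-lutidine, CH2Cl2, −78 °C; cold work-up, used at once
Reagents that add atoms: triflic anhydride, O=S(=O)(OS(=O)(=O)C(F)(F)F)C(F)(F)F
Why: O-sulfonylation of the primary alcohol leaves the stereocentre untouched and gives an electrophile reactive enough for a quaternary C-alkylation, for which a β-alkoxy iodide would be too sluggish.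

Step 3
Reactants: 3 6-methylcarvone; 5 triflate of (S)-solketal
Product: 7 acetonide ketone (C10 methyl cis and dioxolanylmethyl chain trans to the C5 isopropenyl group), via lithium enolate of 6-methylcarvone 6 (not isolated)
Conditions: LDA, THF, −78 → −20 °C; then 5 in THF, −78 → −20 °C
Reagents that add atoms: none
Why: Enolate alkylation (SN2 on the primary triflate) in which the electrophile enters the planar tetrasubstituted enolate on the face anti to the neighbouring isopropenyl group, which sets C10, while C2 is carried over unchanged from solketal.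

Step 4
Reactants: 7 acetonide ketone
Product: 8 keto diol
Conditions: AcOH/H2O 4:1, THF, 40 °C
Reagents that add atoms: none
Why: Acid-catalysed acetal hydrolysis, mild enough to leave the isopropenyl group and the enone untouched.

Step 5
Reactants: 8 keto diol
Product: 9 bis-TBS ether
Conditions: TBSCl, imidazole, DMAP (cat.), DMF, rt → 40 °C
Reagents that add atoms: tert-butyldimethylsilyl chloride, CC(C)(C)[Si](C)(C)Cl
Why: Standard silyl ether formation at the primary and the secondary hydroxyl, under conditions too mild to silylate the enone.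

Step 6
Reactants: 9 bis-TBS ether
Product: 10 primary alcohol (C2 silyl ether kept)
Conditions: HF·pyridine, pyridine, THF, 0 °C
Reagents that add atoms: none
Why: Selective desilylation, since the primary TBS ether is cleaved much faster than the secondary one under buffered HF·pyridine and the acidic medium prevents silyl migration.

Step 7
Reactants: 10 primary alcohol
Product: 11 keto aldehyde (C3 aldehyde with C2 silyloxy group)
Conditions: Dess–Martin periodinane, CH2Cl2, 0 °C → rt; used directly
Reagents that add atoms: none
Why: Dess–Martin oxidation is neutral and base-free, so the α-silyloxy stereocentre C2 should not epimerise and neither olefin is touched.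

Step 8
Reactants: 11 keto aldehyde
Product: 14 hydroxy enone (3-hydroxy-2-TBS-oxy-11-nor-ent-drim-7-en-9-one), via C4 tertiary radical 12 (not isolated), via C3 alkoxyl radical 13 (not isolated)
Conditions: Fe(acac)3 (30 mol %), PhSiH3 (2.5 equiv, added slowly), degassed EtOH, 50 °C
Reagents that add atoms: none
Why: Proposed new method: an iron hydride generated from Fe(acac)3 and PhSiH3 in ethanol transfers a hydrogen atom to the CH2 terminus of the isopropenyl group (Markovnikov-selective metal-hydride HAT), which completes the C4 gem-dimethyl group and gives tertiary radical 12; 12 adds to the C3 aldehyde carbon and the resulting alkoxyl radical 13 is reduced to the alcohol by iron(II)/ethanol or by Si–H. The closest known reaction types are the iron-hydride HAT reductive cyclisation of alkene-tethered ketones and the tin-hydride 6-exo cyclisation of alkyl radicals onto aldehydes; an aldehyde has not been shown as the acceptor under iron-hydride HAT conditions. Ring A closes in the 6-exo-trig mode onto the C=O group (new bond C3–C4) and can only be trans-fused, because C1 and C4 are already trans on ring B (C5 from carvone, C10 from step 3). The new stereocentre C3 is controlled by the chair-like transition state that keeps the C2 silyloxy group equatorial and turns the carbonyl oxygen equatorial, and by the reversibility of the addition (β-scission of 13 back to 12), which drains the axial alkoxyl radical into the more stable equatorial one, trans to O2. The step needs chemoselective hydrogen-atom transfer to the electron-rich 1,1-disubstituted olefin and not to the electron-poor trisubstituted enone olefin, which the electronics of the two olefins secure, and ring closure ahead of a second hydrogen transfer to 12, which is favoured by the fast 6-exo addition to an aldehyde, slow silane addition and rapid quenching of 13 in ethanol. No other closure is open to 12, since attack on the enone would need a four-membered ring or a 5-endo mode.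

Step 9
Reactants: 14 hydroxy enone
Product: 15 bis-TBS enone
Conditions: TBSOTf, 2,6-lutidine, CH2Cl2, 0 °C → rt
Reagents that add atoms: tert-butyldimethylsilyl triflate, CC(C)(C)[Si](C)(C)OS(=O)(=O)C(F)(F)F
Why: Silyl triflate silylation is the standard way to protect a hindered secondary alcohol next to a gem-dimethyl carbon, and since both oxygens end up silylated a 1,2-silyl shift in step 8 would be without consequence.

Step 10
Reactants: 15 bis-TBS enone
Product: 16 conjugated diene (C9=C11 exocyclic methylene)
Conditions: Ph3PCH3Br, KOtBu, toluene, 80 °C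
Reagents that add atoms: methyltriphenylphosphonium bromide, C[P+](c1ccccc1)(c1ccccc1)c1ccccc1.[Br-]
Why: Wittig methylenation under the forcing conditions used for hindered ketones; C10 is quaternary and C5 is not part of the enolisable system, so no stereocentre can be lost.

Step 11
Reactants: 16 conjugated diene
Product: 18 C11 primary alcohol, via B-alkyl-9-BBN adduct 17 (not isolated)
Conditions: 9-BBN, THF, 0 °C → 50 °C; then NaOH, H2O2, 0 °C → rt
Reagents that add atoms: hydrogen peroxide, OO
Why: Hydroboration–oxidation in which the bulky borane adds only to the exocyclic 1,1-disubstituted olefin of the diene with boron at C11, and hydrogen is delivered to C9 on the face anti to the axial C10 methyl, which sets C9 with C11 equatorial and cis to that methyl.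

Step 12
Reactants: 18 C11 primary alcohol; 19 umbelliferone
Product: 20 bis-TBS ether of the target
Conditions: PPh3, DIAD, THF, 0 °C → rt (50 °C if slow)
Reagents that add atoms: none
Why: Mitsunobu etherification of a primary alcohol with an acidic phenol (7-hydroxycoumarin), at a carbon that is no stereocentre, while both secondary oxygens are masked.

Step 13
Reactants: 20 bis-TBS ether of the target
Product: 21 CNP0124364.1
Conditions: HF·pyridine, pyridine, THF, 0 → 40 °C
Reagents that add atoms: none
Why: Fluoride-driven desilylation of both secondary silyl ethers under buffered acidic conditions that should spare the coumarin lactone, the aryl alkyl ether and the trisubstituted olefin.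

**Compound list**

1 | (S)-carvone, (5S)-2-methyl-5-(prop-1-en-2-yl)cyclohex-2-en-1-one | CC1=CC[C@H](C(C)=C)CC1=O | starting material
2 | carvone lithium dienolate (cross-conjugated, O–Li at C1, C1=C6) | CC1=CC[C@H](C(C)=C)C=C1O[Li] | intermediate
3 | 6-methylcarvone, (5S)-2,6-dimethyl-5-(prop-1-en-2-yl)cyclohex-2-en-1-one, C6 epimers; the (5S,6R)-trans epimer is drawn | CC1=CC[C@H](C(C)=C)[C@@H](C)C1=O | intermediate
4 | (S)-solketal, [(4S)-2,2-dimethyl-1,3-dioxolan-4-yl]methanol | OC[C@H]1COC(C)(C)O1 | starting material
5 | triflate of (S)-solketal, [(4R)-2,2-dimethyl-1,3-dioxolan-4-yl]methyl trifluoromethanesulfonate | FC(F)(F)S(=O)(=O)OC[C@H]1COC(C)(C)O1 | intermediate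
6 | lithium enolate of 6-methylcarvone (tetrasubstituted, C1=C6) | CC1=CC[C@H](C(C)=C)C(C)=C1O[Li] | intermediate
7 | (5R,6R)-6-{[(4S)-2,2-dimethyl-1,3-dioxolan-4-yl]methyl}-2,6-dimethyl-5-(prop-1-en-2-yl)cyclohex-2-en-1-one | CC1=CC[C@H](C(C)=C)[C@@](C)(C[C@H]2COC(C)(C)O2)C1=O | intermediate
8 | (5R,6R)-6-[(2S)-2,3-dihydroxypropyl]-2,6-dimethyl-5-(prop-1-en-2-yl)cyclohex-2-en-1-one | CC1=CC[C@H](C(C)=C)[C@@](C)(C[C@H](O)CO)C1=O | intermediate
9 | (5R,6R)-6-[(2S)-2,3-bis(tert-butyldimethylsilyloxy)propyl]-2,6-dimethyl-5-(prop-1-en-2-yl)cyclohex-2-en-1-one | CC1=CC[C@H](C(C)=C)[C@@](C)(C[C@H](O[Si](C)(C)C(C)(C)C)CO[Si](C)(C)C(C)(C)C)C1=O | intermediate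
10 | (5R,6R)-6-[(2S)-2-(tert-butyldimethylsilyloxy)-3-hydroxypropyl]-2,6-dimethyl-5-(prop-1-en-2-yl)cyclohex-2-en-1-one | CC1=CC[C@H](C(C)=C)[C@@](C)(C[C@H](O[Si](C)(C)C(C)(C)C)CO)C1=O | intermediate
11 | (5R,6R)-6-[(2S)-2-(tert-butyldimethylsilyloxy)-3-oxopropyl]-2,6-dimethyl-5-(prop-1-en-2-yl)cyclohex-2-en-1-one | CC1=CC[C@H](C(C)=C)[C@@](C)(C[C@H](O[Si](C)(C)C(C)(C)C)C=O)C1=O | intermediate
12 | C4 tertiary radical (hydrogen atom added to the isopropenyl CH2 of 11) | CC1=CC[C@H]([C](C)C)[C@@](C)(C[C@H](O[Si](C)(C)C(C)(C)C)C=O)C1=O | intermediate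
13 | C3 alkoxyl radical of the closed trans-decalin | CC1=CC[C@@H]2C(C)(C)[C@H]([O])[C@@H](O[Si](C)(C)C(C)(C)C)C[C@@]2(C)C1=O | intermediate
14 | (4aR,6S,7S,8aR)-7-(tert-butyldimethylsilyloxy)-6-hydroxy-2,5,5,8a-tetramethyl-4a,5,6,7,8,8a-hexahydronaphthalen-1(4H)-one (3-hydroxy-2-TBS-oxy-11-nor-ent-drim-7-en-9-one; O2 and O3 trans-diequatorial) | CC1=CC[C@@H]2C(C)(C)[C@H](O)[C@@H](O[Si](C)(C)C(C)(C)C)C[C@@]2(C)C1=O | intermediate
15 | (4aR,6S,7S,8aR)-6,7-bis(tert-butyldimethylsilyloxy)-2,5,5,8a-tetramethyl-4a,5,6,7,8,8a-hexahydronaphthalen-1(4H)-one | CC1=CC[C@@H]2C(C)(C)[C@H](O[Si](C)(C)C(C)(C)C)[C@@H](O[Si](C)(C)C(C)(C)C)C[C@@]2(C)C1=O | intermediate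
16 | 2,3-bis(TBS-oxy)-ent-drima-7,9(11)-diene (C9 exocyclic methylene conjugated with C7=C8) | CC1=CC[C@@H]2C(C)(C)[C@H](O[Si](C)(C)C(C)(C)C)[C@@H](O[Si](C)(C)C(C)(C)C)C[C@@]2(C)C1=C | intermediate
17 | B-alkyl-9-BBN adduct of 16 (boron on C11, hydrogen on C9 anti to the C10 methyl) | CC1=CC[C@@H]2C(C)(C)[C@H](O[Si](C)(C)C(C)(C)C)[C@@H](O[Si](C)(C)C(C)(C)C)C[C@@]2(C)[C@@H]1CB1C2CCCC1CCC2 | intermediate
18 | [(1R,4aS,6S,7S,8aR)-6,7-bis(tert-butyldimethylsilyloxy)-2,5,5,8a-tetramethyl-1,4,4a,5,6,7,8,8a-octahydronaphthalen-1-yl]methanol | CC1=CC[C@@H]2C(C)(C)[C@H](O[Si](C)(C)C(C)(C)C)[C@@H](O[Si](C)(C)C(C)(C)C)C[C@@]2(C)[C@@H]1CO | intermediate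
19 | umbelliferone, 7-hydroxy-2H-chromen-2-one | O=c1ccc2ccc(O)cc2o1 | starting material
20 | 7-{[(1R,4aS,6S,7S,8aR)-6,7-bis(tert-butyldimethylsilyloxy)-2,5,5,8a-tetramethyl-1,4,4a,5,6,7,8,8a-octahydronaphthalen-1-yl]methoxy}-2H-chromen-2-one | CC1=CC[C@@H]2C(C)(C)[C@H](O[Si](C)(C)C(C)(C)C)[C@@H](O[Si](C)(C)C(C)(C)C)C[C@@]2(C)[C@@H]1COc1ccc2ccc(=O)oc2c1 | intermediate
21 | CNP0124364.1, 7-{[(1R,4aS,6S,7S,8aR)-6,7-dihydroxy-2,5,5,8a-tetramethyl-1,4,4a,5,6,7,8,8a-octahydronaphthalen-1-yl]methoxy}-2H-chromen-2-one | CC1=CC[C@@H]2C(C)(C)[C@H](O)[C@@H](O)C[C@@]2(C)[C@@H]1COc1ccc2ccc(=O)oc2c1 | target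

**Step count**

Total: 13 steps. Longest linear sequence: 12 steps (steps 1 and 3–13, from (S)-carvone); step 2 is a one-step side branch.

**Steps most likely to fail**

1. Step 8 (proposed new method). What may go wrong is a second hydrogen transfer to the C4 radical before ring closure (plain reduction of the isopropenyl group), silane reduction or hemiacetal formation at the aldehyde, or poor facial selectivity at C3. The fallback uses known chemistry and sets out from alcohol 10. Cobalt-mediated Markovnikov HAT hydrobromination of the isopropenyl group (Co(acac)2, t-BuOOH, Et3SiH, TsBr) should give the C4 bromo alcohol F1, and Dess–Martin oxidation the C4 bromo aldehyde F2. Slow addition of Bu3SnH/AIBN in benzene at 80 °C then generates the same C4 radical in the absence of a metal hydride; its 6-exo closure onto the aldehyde is an established tin-hydride cyclisation, and the alkoxyl radical is quenched by Sn–H. The sequence comes back to the route at hydroxy enone 14.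

2. Step 3. What may go wrong is O-alkylation of the hindered enolate by the hard triflate, or C-alkylation too slow to compete with decomposition of the triflate. The fallback sets out from enolate 6 (made from 3 as in step 3). Alkylation with allyl bromide, which also enters anti to the isopropenyl group, should give the allyl ketone F3. Platinum-catalysed enantioselective diboration of its monosubstituted olefin (B2pin2, Pt2(dba)3, TADDOL-derived phosphonite of the enantiomer that leads to the (S)-diol; 1,1-disubstituted and trisubstituted olefins are inert) gives the 1,2-bis(pinacolboronate) F4. Oxidation with H2O2 buffered at pH 7, chosen to avoid nucleophilic epoxidation of the enone, comes back to the route at diol 8.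

3. Step 11. What may go wrong is poor facial selectivity in the hydrogen delivery to C9, or competing hydroboration modes of the conjugated diene. The fallback sets out from enone 15. A Wittig reaction with methoxymethylenetriphenylphosphorane (MeOCH2PPh3Cl, KHMDS) should give the C11 methyl dienol ether F5. Mild hydrolysis (aqueous oxalic acid, THF) protonates C9 kinetically on the face anti to the C10 methyl and gives the β,γ-unsaturated C11 aldehyde F6. This is reduced at once with NaBH4 in MeOH at 0 °C, before conjugation or epimerisation, and the sequence comes back to the route at alcohol 18.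

**Further compounds**

F1 | step 8 | C4 bromo alcohol (10 with HBr added Markovnikov across the isopropenyl group) | CC1=CC[C@H](C(C)(C)Br)[C@@](C)(C[C@H](O[Si](C)(C)C(C)(C)C)CO)C1=O
F2 | step 8 | C4 bromo aldehyde | CC1=CC[C@H](C(C)(C)Br)[C@@](C)(C[C@H](O[Si](C)(C)C(C)(C)C)C=O)C1=O
F3 | step 3 | allyl ketone, (5R,6R)-2,6-dimethyl-6-(prop-2-en-1-yl)-5-(prop-1-en-2-yl)cyclohex-2-en-1-one | CC1=CC[C@H](C(C)=C)[C@@](C)(CC=C)C1=O
F4 | step 3 | 1,2-bis(pinacolboronate) of F3 (configured to give the (S)-diol) | CC1=CC[C@H](C(C)=C)[C@@](C)(C[C@H](B2OC(C)(C)C(C)(C)O2)CB2OC(C)(C)C(C)(C)O2)C1=O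
F5 | step 11 | C11 methyl dienol ether (E/Z mixture) | CC1=CC[C@@H]2C(C)(C)[C@H](O[Si](C)(C)C(C)(C)C)[C@@H](O[Si](C)(C)C(C)(C)C)C[C@@]2(C)C1=COC
F6 | step 11 | β,γ-unsaturated C11 aldehyde | CC1=CC[C@@H]2C(C)(C)[C@H](O[Si](C)(C)C(C)(C)C)[C@@H](O[Si](C)(C)C(C)(C)C)C[C@@]2(C)[C@@H]1C=O
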